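**Plan**

- Retrosynthesis cuts (a) the two O–CH3 bonds, then (b) two C–C bonds of the quinone ring: the bond from the ring carbon bearing the 2,7-disubstituted indole to its oxygen-bearing neighbour (ring closure) and, across the ring, the bond from the carbon bearing the plain indol-3-yl to its oxygen-bearing neighbour (union of the halves). Then (c) the exocyclic C=C of a dioxolanone-masked pyruvate, the C3–CHO and C7–prenyl bonds, and the pyrrole ring of the substituted indole.
- Enabling feature: the quinone ring is the bis-enol ether of cyclohexane-1,2,4,5-tetraone. Its C3 and C6 each carry an indol-3-yl group and lie between two oxygenated carbons, so the ring is two indolyl–C–C(O)–C(O) pyruvate units joined head to tail at the oxidation level of two α-keto esters, as in the biosynthesis of bis-indolylquinones from two indolepyruvates.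
- Forward: a Fischer synthesis makes the substituted indole; Stille prenylation, formylation and a Wittig reaction turn it into an arylidene-dioxolanone (an acetone-masked, acyl-activated indolylpyruvate). A Claisen–Dieckmann cascade with methyl indol-3-ylpyruvate then builds the six-membered carbocycle as the last ring, and O-methylation finishes.
- Stereochemistry: the target has no stereocentre and no stereogenic double bond; the Z geometry of 13 disappears in the cascade.

Key step: step 8

Remark: 1, 3, 6, 9 and 14 are taken as commercial; 15 (largely enolic in solution) and 17 (rapidly equilibrating hydroxyquinone tautomers) are drawn as single tautomers.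

**Route**

Step 1
Reactants: 1 2,2-dimethylbut-3-enoic acid
Product: 2 3,3-dimethylpent-4-en-2-one
Conditions: MeLi (2.2 equiv), Et2O, 0 °C → rt; inverse quench into cold 1 M HCl
Reagents that add atoms: methyllithium [Li]C
Why: Organolithium addition to a lithium carboxylate gives a geminal dilithium alkoxide that releases the methyl ketone only on quench, and the quaternary α-carbon excludes enolisation on that side.

Step 2
Reactants: 2 3,3-dimethylpent-4-en-2-one; 3 (2-bromophenyl)hydrazine hydrochloride
Product: 5 7-bromo-2-(2-methylbut-3-en-2-yl)-1H-indole, via hydrazone 4 (not isolated)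
Conditions: EtOH, 70 °C; then ZnCl2 (3 equiv), AcOH, 100 °C
Reagents that add atoms: none
Why: Fischer indole synthesis, in which the hydrazone can form an ene-hydrazine only toward its methyl group and the [3,3]-shift can use only the one free ortho position, so the 2-tert-alkyl-7-bromoindole is the single indole expected.

Step 3
Reactants: 5 7-bromo-2-(2-methylbut-3-en-2-yl)-1H-indole; 6 tributyl(3-methylbut-2-en-1-yl)stannane
Product: 7 2-(2-methylbut-3-en-2-yl)-7-(3-methylbut-2-en-1-yl)-1H-indole
Conditions: Pd(PPh3)4 (5 mol %), DMF, 100 °C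
Reagents that add atoms: none
Why: Stille coupling, with oxidative addition of the aryl bromide to zerovalent palladium and transfer of the allyl group from tin, which should deliver the linear prenyl arene and tolerates the free N–H.

Step 4
Reactants: 7 2-(2-methylbut-3-en-2-yl)-7-(3-methylbut-2-en-1-yl)-1H-indole
Product: 8 2-(2-methylbut-3-en-2-yl)-7-(3-methylbut-2-en-1-yl)-1H-indole-3-carbaldehyde
Conditions: POCl3, DMF, 0 → 40 °C; then aq. NaOH, 0 °C → rt
Reagents that add atoms: N,N-dimethylformamide CN(C)C=O; water O
Why: Vilsmeier–Haack formylation at C3, the only free nucleophilic position of the 2-substituted indole, by a chloroiminium ion that should leave both alkenes alone.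

Step 5
Reactants: 9 2,2-dimethyl-1,3-dioxolan-4-one
Product: 11 (2,2-dimethyl-5-oxo-1,3-dioxolan-4-yl)triphenylphosphonium bromide, via bromodioxolanone 10 (not isolated)
Conditions: NBS (1.05 equiv), AIBN (cat.), PhCF3, 80 °C; filter; then PPh3, toluene, rt
Reagents that add atoms: N-bromosuccinimide O=C1CCC(=O)N1Br; triphenylphosphine c1ccc(cc1)P(c1ccccc1)c1ccccc1
Why: Wohl–Ziegler radical bromination at the captodative C5–H (flanked by ring oxygen and lactone carbonyl) followed by SN2 quaternisation of the phosphine by the reactive α-bromo lactone.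

Step 6
Reactants: 8 2-(2-methylbut-3-en-2-yl)-7-(3-methylbut-2-en-1-yl)-1H-indole-3-carbaldehyde; 11 (2,2-dimethyl-5-oxo-1,3-dioxolan-4-yl)triphenylphosphonium bromide
Product: 13 (5Z)-2,2-dimethyl-5-{[2-(2-methylbut-3-en-2-yl)-7-(3-methylbut-2-en-1-yl)-1H-indol-3-yl]methylidene}-1,3-dioxolan-4-one, via phosphorus ylide 12 (not isolated)
Conditions: 11 (1.5 equiv), Et3N (1.5 equiv), toluene, rt; then 8, 110 °C
Reagents that add atoms: none
Why: Wittig olefination with a stabilised ylide too weakly basic to deprotonate the indole N–H, expected to give the Z alkene (aryl trans to the lactone carbonyl), although either geometry would serve in step 8.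

Step 7
Reactants: 14 3-(1H-indol-3-yl)-2-oxopropanoic acid
Product: 15 methyl 3-(1H-indol-3-yl)-2-oxopropanoate
Conditions: TMSCHN2 (1.05 equiv), PhMe/MeOH, 0 °C
Reagents that add atoms: trimethylsilyldiazomethane C[Si](C)(C)C=[N+]=[N-]
Why: Carboxylic acid O-methylation by diazomethane released from TMSCHN2 and methanol, in which the acid reacts far faster than the enol O–H or the indole N–H.

Step 8
Reactants: 15 methyl 3-(1H-indol-3-yl)-2-oxopropanoate; 13 (5Z)-2,2-dimethyl-5-{[2-(2-methylbut-3-en-2-yl)-7-(3-methylbut-2-en-1-yl)-1H-indol-3-yl]methylidene}-1,3-dioxolan-4-one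
Product: 17 2,5-dihydroxy-3-(1H-indol-3-yl)-6-[2-(2-methylbut-3-en-2-yl)-7-(3-methylbut-2-en-1-yl)-1H-indol-3-yl]cyclohexa-2,5-diene-1,4-dione, via open-chain trioxohexanoate 16 (not isolated)
Conditions: 15 (1.2 equiv), LiHMDS (1.2 equiv), THF, −78 °C; 13, −78 °C → rt; then KOtBu (1.2 equiv), DMF, rt → 50 °C; 1 M HCl, 0 °C
Reagents that add atoms: none
Why: Proposed new method: the lithium enolate of 15 is C-acylated at its indolylmethine carbon by the lactone carbonyl of 13 (Claisen condensation), the tetrahedral intermediate collapses with loss of acetone and so unmasks the enolate of the second pyruvate unit in 16, whose carbon, once KOtBu in DMF has formed the dianion and loosened the lithium chelate, attacks the methyl ester (Dieckmann condensation) to close the carbocycle, after which loss of methoxide and enolisation give the dianion of 17; the sequence copies the head-to-tail Claisen–Dieckmann union of two indolylpyruvate units by which bis-indolylquinones arise in nature. The closest known reaction types are the C-acylation of ester enolates by 5-ylidene-1,3-dioxolan-4-ones used for pulvinones and the alkoxide-induced rearrangement of enol lactones to cyclic 1,3-diones (ylidenebutenolide to cyclopentenedione, pyrandione to terphenylquinone), but their combination on an α-keto ester enolate and for a bis-indolylquinone is untested. The ring closes in the 6-(enolendo)-exo-trig mode, and no stereocentre is created because all six ring carbons end sp2-hybridised. The step needs cross-coupling over homo-coupling and a fixed order of bond formation: 13 has no acidic C–H and its ketone is locked in the enol-ether ring, so it can act only as acyl donor until the acyl transfer itself releases its nucleophilic carbon, which therefore must form the second, ring-closing bond, while 15 reacts as a preformed enolate that cannot serve as an aldol acceptor. C- over O-acylation and C- over O-ring closure should be secured thermodynamically, since enol esters and the six-membered enol lactone are acyl donors that alkoxide reopens, whereas the doubly deprotonated dihydroxyquinone is a bis-vinylogous carboxylate and the sink of the manifold.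

Step 9
Reactants: 17 2,5-dihydroxy-3-(1H-indol-3-yl)-6-[2-(2-methylbut-3-en-2-yl)-7-(3-methylbut-2-en-1-yl)-1H-indol-3-yl]cyclohexa-2,5-diene-1,4-dione
Product: 18 2,5-dimethoxy-3-(1H-indol-3-yl)-6-[2-(2-methylbut-3-en-2-yl)-7-(3-methylbut-2-en-1-yl)-1H-indol-3-yl]cyclohexa-2,5-diene-1,4-dione
Conditions: TMSCHN2 (3 equiv), CH2Cl2/MeOH, 0 °C → rt
Reagents that add atoms: trimethylsilyldiazomethane C[Si](C)(C)C=[N+]=[N-]
Why: Diazomethane-type O-methylation of the two vinylogous carboxylic acid hydroxyls of the hydroxyquinone, which are far more acidic than the indole N–H groups and should give the para-quinone dimethyl ether.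

**Compound list**

1 | 2,2-dimethylbut-3-enoic acid | C=CC(C)(C)C(=O)O | starting material
2 | 3,3-dimethylpent-4-en-2-one | CC(=O)C(C)(C)C=C | intermediate
3 | (2-bromophenyl)hydrazine hydrochloride | NNc1ccccc1Br.Cl | starting material
4 | (E)-1-(2-bromophenyl)-2-(3,3-dimethylpent-4-en-2-ylidene)hydrazine | C/C(=N\Nc1ccccc1Br)C(C)(C)C=C | intermediate
5 | 7-bromo-2-(2-methylbut-3-en-2-yl)-1H-indole | C=CC(C)(C)c1cc2cccc(Br)c2[nH]1 | intermediate
6 | tributyl(3-methylbut-2-en-1-yl)stannane | CCCC[Sn](CCCC)(CCCC)CC=C(C)C | starting material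
7 | 2-(2-methylbut-3-en-2-yl)-7-(3-methylbut-2-en-1-yl)-1H-indole | C=CC(C)(C)c1cc2cccc(CC=C(C)C)c2[nH]1 | intermediate
8 | 2-(2-methylbut-3-en-2-yl)-7-(3-methylbut-2-en-1-yl)-1H-indole-3-carbaldehyde | C=CC(C)(C)c1[nH]c2c(CC=C(C)C)cccc2c1C=O | intermediate
9 | 2,2-dimethyl-1,3-dioxolan-4-one | CC1(C)OCC(=O)O1 | starting material
10 | 5-bromo-2,2-dimethyl-1,3-dioxolan-4-one (racemic) | CC1(C)OC(Br)C(=O)O1 | intermediate
11 | (2,2-dimethyl-5-oxo-1,3-dioxolan-4-yl)triphenylphosphonium bromide (racemic) | CC1(C)OC(C(=O)O1)[P+](c1ccccc1)(c1ccccc1)c1ccccc1.[Br-] | intermediate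
12 | 2,2-dimethyl-5-(triphenylphosphoranylidene)-1,3-dioxolan-4-one | CC1(C)OC(=P(c2ccccc2)(c2ccccc2)c2ccccc2)C(=O)O1 | intermediate
13 | (5Z)-2,2-dimethyl-5-{[2-(2-methylbut-3-en-2-yl)-7-(3-methylbut-2-en-1-yl)-1H-indol-3-yl]methylidene}-1,3-dioxolan-4-one | O=C1OC(C)(C)O/C1=C\c1c(C(C)(C)C=C)[nH]c2c(CC=C(C)C)cccc12 | intermediate
14 | 3-(1H-indol-3-yl)-2-oxopropanoic acid (indole-3-pyruvic acid) | O=C(O)C(=O)Cc1c[nH]c2ccccc12 | starting material
15 | methyl 3-(1H-indol-3-yl)-2-oxopropanoate | COC(=O)C(=O)Cc1c[nH]c2ccccc12 | intermediate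
16 | methyl 3-(1H-indol-3-yl)-6-[2-(2-methylbut-3-en-2-yl)-7-(3-methylbut-2-en-1-yl)-1H-indol-3-yl]-2,4,5-trioxohexanoate (present as its enolates) | COC(=O)C(=O)C(c1c[nH]c2ccccc12)C(=O)C(=O)Cc1c(C(C)(C)C=C)[nH]c2c(CC=C(C)C)cccc12 | intermediate
17 | 2,5-dihydroxy-3-(1H-indol-3-yl)-6-[2-(2-methylbut-3-en-2-yl)-7-(3-methylbut-2-en-1-yl)-1H-indol-3-yl]cyclohexa-2,5-diene-1,4-dione | C=CC(C)(C)c1[nH]c2c(CC=C(C)C)cccc2c1C1=C(O)C(=O)C(c2c[nH]c3ccccc23)=C(O)C1=O | intermediate
18 | 2,5-dimethoxy-3-(1H-indol-3-yl)-6-[2-(2-methylbut-3-en-2-yl)-7-(3-methylbut-2-en-1-yl)-1H-indol-3-yl]cyclohexa-2,5-diene-1,4-dione | C=CC(C)(C)c1[nH]c2c(CC=C(C)C)cccc2c1C1=C(OC)C(=O)C(c2c[nH]c3ccccc23)=C(OC)C1=O | target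

**Count**

Total steps: 9. Longest linear sequence: 7 steps (steps 1, 2, 3, 4, 6, 8, 9); steps 5 and 7 are side branches.

**Steps most likely to fail, with fallbacks**

Step 8 (proposed new method). The ambident enolate of 15 may be acylated at oxygen instead of carbon. The lactone carbonyl of 13, conjugated with the electron-rich indole, may be too weak an acyl donor. The liberated enolate may close through oxygen and stall at an enol lactone. The fallback uses the known acid-promoted conjugate addition of indoles to a halogenated quinone and sets out from 7. Indole 7 and 2,5-dichloro-1,4-benzoquinone under acid promotion (AcOH, or catalytic HCl in THF if the hindered indole is sluggish) should give 2,5-dichloro-3-[2-(2-methylbut-3-en-2-yl)-7-(3-methylbut-2-en-1-yl)-1H-indol-3-yl]benzene-1,4-diol F1. DDQ in the same flask should oxidise it to 2,5-dichloro-3-[2-(2-methylbut-3-en-2-yl)-7-(3-methylbut-2-en-1-yl)-1H-indol-3-yl]cyclohexa-2,5-diene-1,4-dione F2. Commercial indole in AcOH should add at the remaining free quinone carbon to give 2,5-dichloro-3-(1H-indol-3-yl)-6-[2-(2-methylbut-3-en-2-yl)-7-(3-methylbut-2-en-1-yl)-1H-indol-3-yl]benzene-1,4-diol F3, reoxidised by DDQ to 2,5-dichloro-3-(1H-indol-3-yl)-6-[2-(2-methylbut-3-en-2-yl)-7-(3-methylbut-2-en-1-yl)-1H-indol-3-yl]cyclohexa-2,5-diene-1,4-dione F4. Heating F4 with NaOH in aqueous MeOH, then acidifying, should replace both chlorides by hydroxyl and return to the route at 17.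

Step 6. The stabilised ylide may add too slowly to the hindered aldehyde, whose carbonyl is deactivated as a vinylogous amide, and may decompose thermally first. The fallback forms the same C=C bond from the nucleophilic indole carbon instead of from the aldehyde; it sets out from 7 and 9 and bypasses 8. Heating 9 with tert-butoxybis(dimethylamino)methane should give (5Z)-5-[(dimethylamino)methylidene]-2,2-dimethyl-1,3-dioxolan-4-one F5. In AcOH this enaminone should be attacked at its iminium carbon by C3 of 7 and lose dimethylamine (addition–elimination of an indole to a 3-(dimethylamino)propenoate), returning to the route at 13.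

Step 2. The 1,1-dimethylallyl alkene may be lost or rearranged by protonation under the hot acidic conditions, and the sigmatropic shift of the electron-poor ortho-bromo ene-hydrazine may be sluggish. The fallback builds the pyrrole ring by alkyne hydroamination and sets out from 2. Enol phosphate formation and elimination (LDA, ClP(O)(OEt)2, then LDA, THF, −78 °C → rt) should give 3,3-dimethylpent-4-en-1-yne F6. Sonogashira coupling with commercial 2-bromo-6-iodoaniline at the C–I bond (PdCl2(PPh3)2, CuI, Et3N, rt) should give 2-bromo-6-(3,3-dimethylpent-4-en-1-yn-1-yl)aniline F7. Base-mediated 5-endo-dig cyclisation (KOtBu, NMP, rt) returns to the route at 5.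

**Further compounds**

F1 | step 8 | 2,5-dichloro-3-[2-(2-methylbut-3-en-2-yl)-7-(3-methylbut-2-en-1-yl)-1H-indol-3-yl]benzene-1,4-diol | Oc1cc(Cl)c(O)c(-c2c(C(C)(C)C=C)[nH]c3c(CC=C(C)C)cccc23)c1Cl
F2 | step 8 | 2,5-dichloro-3-[2-(2-methylbut-3-en-2-yl)-7-(3-methylbut-2-en-1-yl)-1H-indol-3-yl]cyclohexa-2,5-diene-1,4-dione | O=C1C=C(Cl)C(=O)C(c2c(C(C)(C)C=C)[nH]c3c(CC=C(C)C)cccc23)=C1Cl
F3 | step 8 | 2,5-dichloro-3-(1H-indol-3-yl)-6-[2-(2-methylbut-3-en-2-yl)-7-(3-methylbut-2-en-1-yl)-1H-indol-3-yl]benzene-1,4-diol | Oc1c(Cl)c(-c2c(C(C)(C)C=C)[nH]c3c(CC=C(C)C)cccc23)c(O)c(Cl)c1-c1c[nH]c2ccccc12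
F4 | step 8 | 2,5-dichloro-3-(1H-indol-3-yl)-6-[2-(2-methylbut-3-en-2-yl)-7-(3-methylbut-2-en-1-yl)-1H-indol-3-yl]cyclohexa-2,5-diene-1,4-dione | C=CC(C)(C)c1[nH]c2c(CC=C(C)C)cccc2c1C1=C(Cl)C(=O)C(c2c[nH]c3ccccc23)=C(Cl)C1=O
F5 | step 6 | (5Z)-5-[(dimethylamino)methylidene]-2,2-dimethyl-1,3-dioxolan-4-one | CN(C)/C=C1\OC(C)(C)OC1=O
F6 | step 2 | 3,3-dimethylpent-4-en-1-yne | C#CC(C)(C)C=C
F7 | step 2 | 2-bromo-6-(3,3-dimethylpent-4-en-1-yn-1-yl)aniline | Nc1c(Br)cccc1C#CC(C)(C)C=C
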